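**Retrosynthetic overview**

1. Target ⇐ epoxidation of the C8=C9 alkene on the face away from the angular CH3 and the ester; ester ⇐ 6-alcohol ⇐ 6-ketone (hydride anti to the angular CH3).
2. Seven-membered ring (formed last) ⇐ ring-closing metathesis between an allyl group on C1 and a 2-methylallyl carbinol on C5.
3. Quaternary C1 ⇐ anionic oxy-Cope rearrangement that moves an allyl group from the C6 carbinol to C1 of a cyclopentenyl carbinol; the C6 carbinol relays the C4 configuration, and C5 is then set by equilibration.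
4. Five-membered ring (formed first) ⇐ ozonolysis and intramolecular aldol condensation of (S)-terpinen-4-ol, whose carbinol carbon becomes C4.

Assumption: (S)-(+)-terpinen-4-ol is bought in high enantiomeric purity; its ee fixes that of everything downstream.

Atom labels C1–C10 in the comments follow the target skeleton: C1 = ring-fusion carbon bearing CH3, C2, C3, C4 = C(OH)(isopropyl), C5 = ring-fusion CH, C6 = CH–O(ester), C7, C8 = epoxide carbon bearing CH3, C9 = epoxide CH, C10. The stereochemical arguments in steps 4, 5, 9 and 11 are conformational models, not precedent.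

**Route**

Step 1
Reactants: 1 (S)-(+)-terpinen-4-ol
Product: 4 (5R)-5-hydroxy-2-methyl-5-(propan-2-yl)cyclopent-1-ene-1-carbaldehyde, via secondary ozonide 2 (not isolated), via keto aldehyde 3 (not isolated)
Conditions: O3, CH2Cl2, −78 °C; Me2S, −78 °C to rt; then piperidine (0.3 equiv), AcOH (0.3 equiv), 40 °C
Reagents that add atoms: ozone, [O-][O+]=O
Why: Ozonolysis followed by enamine-mediated intramolecular aldol condensation (aldehyde α-carbon onto the methyl ketone, 5-ring closure, as in the limonene series) gives the cyclopentene carbaldehyde; the carbinol carbon (future C4) is untouched.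

Step 2
Reactants: 4 (5R)-5-hydroxy-2-methyl-5-(propan-2-yl)cyclopent-1-ene-1-carbaldehyde; 5 allylmagnesium bromide
Product: 6 1-[(5R)-5-hydroxy-2-methyl-5-(propan-2-yl)cyclopent-1-en-1-yl]but-3-en-1-ol (both C1 epimers, 1R expected to predominate)
Conditions: allylmagnesium bromide (2.5 equiv), THF, −78 °C
Reagents that add atoms: allylmagnesium bromide, C=CC[Mg]Br
Why: Grignard 1,2-addition to the enal (allyl Grignards add 1,2); the new carbinol centre is erased in step 3, so its ratio does not matter.

Step 3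
Reactants: 6 1-[(5R)-5-hydroxy-2-methyl-5-(propan-2-yl)cyclopent-1-en-1-yl]but-3-en-1-ol
Product: 7 1-[(5R)-5-hydroxy-2-methyl-5-(propan-2-yl)cyclopent-1-en-1-yl]but-3-en-1-one
Conditions: Dess–Martin periodinane, pyridine, CH2Cl2, 0 °C
Reagents that add atoms: none
Why: Dess–Martin oxidation of the secondary alcohol under buffered, neutral conditions leaves the tertiary alcohol alone and does not move the β,γ-alkene into conjugation.

Step 4
Reactants: 7 1-[(5R)-5-hydroxy-2-methyl-5-(propan-2-yl)cyclopent-1-en-1-yl]but-3-en-1-one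
Product: 8 (1S)-1-[(5R)-5-hydroxy-2-methyl-5-(propan-2-yl)cyclopent-1-en-1-yl]but-3-en-1-ol
Conditions: Zn(BH4)2, Et2O, −30 °C
Reagents that add atoms: none
Why: Chelation-controlled 1,2-reduction: zinc bridges the tertiary hydroxyl and the ketone oxygen, which turns the C=O toward the hydroxyl face and the allyl CH2 toward the isopropyl face, and hydride enters from the open side next to the ring CH3 (the other side is closed by the quaternary carbinol carbon), giving the 1S carbinol.

Step 5
Reactants: 8 (1S)-1-[(5R)-5-hydroxy-2-methyl-5-(propan-2-yl)cyclopent-1-en-1-yl]but-3-en-1-ol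
Product: 12 (1R,2R,5R)-2-hydroxy-5-methyl-2-(propan-2-yl)-5-(prop-2-en-1-yl)cyclopentane-1-carbaldehyde, via potassium alkoxide 9 (not isolated), via potassium enolate 10 (not isolated), via epimeric aldehyde 11 (not isolated)
Conditions: KN(SiMe3)2 (1.05 equiv), 18-crown-6, THF, −40 to 40 °C; AcOH, −78 °C; then DBU (0.1 equiv), CH2Cl2, 0 °C
Reagents that add atoms: none
Why: Anionic oxy-Cope rearrangement ([3,3]-sigmatropic, chair): in the alkoxide hydrogen-bonded to the tertiary OH the carbinol oxygen sits on the hydroxyl face, the carbinol H eclipses the ring CH3 (least allylic strain) and the allyl group stands on the isopropyl face, so the new C1–C10 bond forms cis to isopropyl (quaternary C1), and base equilibration of the only enolisable centre then puts CHO cis to the smaller OH and CH3 groups (C5).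

Step 6
Reactants: 12 (1R,2R,5R)-2-hydroxy-5-methyl-2-(propan-2-yl)-5-(prop-2-en-1-yl)cyclopentane-1-carbaldehyde; 13 (2-methylprop-2-en-1-yl)magnesium chloride
Product: 14 (1S)-1-[(1S,2R,5R)-2-hydroxy-5-methyl-2-(propan-2-yl)-5-(prop-2-en-1-yl)cyclopentyl]-3-methylbut-3-en-1-ol
Conditions: (2-methylprop-2-en-1-yl)magnesium chloride (3 equiv), THF, −78 °C
Reagents that add atoms: (2-methylprop-2-en-1-yl)magnesium chloride, CC(=C)C[Mg]Cl
Why: Grignard addition to the aldehyde; the magnesium chelate with the β-alkoxide and attack anti to the neighbouring CH3 predict the 1S carbinol, but either epimer serves because this centre is oxidised in step 8.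

Step 7
Reactants: 14 (1S)-1-[(1S,2R,5R)-2-hydroxy-5-methyl-2-(propan-2-yl)-5-(prop-2-en-1-yl)cyclopentyl]-3-methylbut-3-en-1-ol
Product: 15 (3R,3aS,4S,8aR)-6,8a-dimethyl-3-(propan-2-yl)-1,2,3,3a,4,5,8,8a-octahydroazulene-3,4-diol
Conditions: second-generation Grubbs catalyst (5 mol %), CH2Cl2 (0.005 M), 40 °C
Reagents that add atoms: none
Why: Ring-closing metathesis of the monosubstituted and the 1,1-disubstituted alkene closes the trans-fused cycloheptene with the trisubstituted C8=C9 bond; no stereocentre is touched and the free hydroxyls are tolerated.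

Step 8
Reactants: 15 (3R,3aS,4S,8aR)-6,8a-dimethyl-3-(propan-2-yl)-1,2,3,3a,4,5,8,8a-octahydroazulene-3,4-diol
Product: 16 (3R,3aR,8aR)-3-hydroxy-6,8a-dimethyl-3-(propan-2-yl)-2,3,3a,5,8,8a-hexahydroazulen-4(1H)-one
Conditions: Dess–Martin periodinane, pyridine, CH2Cl2, 0 °C
Reagents that add atoms: none
Why: Dess–Martin oxidation of the only secondary alcohol under neutral conditions, which keeps the β-hydroxy ketone from retro-aldol cleavage and the β,γ-alkene from conjugating.

Step 9
Reactants: 16 (3R,3aR,8aR)-3-hydroxy-6,8a-dimethyl-3-(propan-2-yl)-2,3,3a,5,8,8a-hexahydroazulen-4(1H)-one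
Product: 17 (3R,3aS,4R,8aR)-6,8a-dimethyl-3-(propan-2-yl)-1,2,3,3a,4,5,8,8a-octahydroazulene-3,4-diol
Conditions: NaBH4, CeCl3·7H2O, MeOH, −78 °C
Reagents that add atoms: none
Why: Luche-type 1,2-reduction in which hydride adds to the ring ketone from the face opposite the angular CH3 (the face of H-3a), giving the 4R alcohol cis to that CH3, in a medium too weakly basic to isomerise the alkene.

Step 10
Reactants: 17 (3R,3aS,4R,8aR)-6,8a-dimethyl-3-(propan-2-yl)-1,2,3,3a,4,5,8,8a-octahydroazulene-3,4-diol; 18 4-(acetyloxy)benzoyl chloride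
Product: 20 (3R,3aS,4R,8aR)-3-hydroxy-6,8a-dimethyl-3-(propan-2-yl)-1,2,3,3a,4,5,8,8a-octahydroazulen-4-yl 4-hydroxybenzoate, via aryl acetate 19 (not isolated)
Conditions: 4-(acetyloxy)benzoyl chloride, Et3N, DMAP, CH2Cl2, 0 °C to rt; then pyrrolidine, 0 °C
Reagents that add atoms: 4-(acetyloxy)benzoyl chloride, CC(=O)Oc1ccc(cc1)C(Cl)=O
Why: DMAP-catalysed acylation of the only secondary hydroxyl (retention at C6, the tertiary OH is inert), then chemoselective aminolysis of the aryl acetate, which is far more electrophilic than the hindered alkyl benzoate.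

Step 11
Reactants: 20 (3R,3aS,4R,8aR)-3-hydroxy-6,8a-dimethyl-3-(propan-2-yl)-1,2,3,3a,4,5,8,8a-octahydroazulen-4-yl 4-hydroxybenzoate
Product: 21 (1R,4R,5S,6R,8R,9S)-8,9-epoxy-4-hydroxydaucan-6-yl 4-hydroxybenzoate (CNP0163817.3)
Conditions: mCPBA, CH2Cl2/aq. pH 8 phosphate buffer, 0 °C
Reagents that add atoms: mCPBA, OOC(=O)c1cccc(Cl)c1
Why: Prilezhaev epoxidation: the peracid adds syn to the trisubstituted alkene from the face opposite the angular CH3 and the aroyloxy group, which both flank the other face, setting C8 and C9 together, while the buffer prevents acid-induced transannular opening by the tertiary OH.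

**Compound list**

1 | (S)-(+)-terpinen-4-ol, (1S)-4-methyl-1-(propan-2-yl)cyclohex-3-en-1-ol | CC1=CC[C@](O)(C(C)C)CC1 | starting material
2 | secondary ozonide (1,2,4-trioxolane) of 1, carbinol carbon unchanged, trioxolane carbons as a mixture | CC12CC[C@@](O)(C(C)C)CC(OO1)O2 | intermediate (not isolated)
3 | (3S)-3-hydroxy-6-oxo-3-(propan-2-yl)heptanal | CC(=O)CC[C@@](O)(C(C)C)CC=O | intermediate (not isolated)
4 | (5R)-5-hydroxy-2-methyl-5-(propan-2-yl)cyclopent-1-ene-1-carbaldehyde | CC1=C(C=O)[C@](O)(C(C)C)CC1 | intermediate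
5 | allylmagnesium bromide | C=CC[Mg]Br | starting material
6 | 1-[(5R)-5-hydroxy-2-methyl-5-(propan-2-yl)cyclopent-1-en-1-yl]but-3-en-1-ol, mixture of C1 epimers | CC1=C(C(O)CC=C)[C@](O)(C(C)C)CC1 | intermediate
7 | 1-[(5R)-5-hydroxy-2-methyl-5-(propan-2-yl)cyclopent-1-en-1-yl]but-3-en-1-one | CC1=C(C(=O)CC=C)[C@](O)(C(C)C)CC1 | intermediate
8 | (1S)-1-[(5R)-5-hydroxy-2-methyl-5-(propan-2-yl)cyclopent-1-en-1-yl]but-3-en-1-ol | CC1=C([C@@H](O)CC=C)[C@](O)(C(C)C)CC1 | intermediate
9 | potassium (1S)-1-[(5R)-5-hydroxy-2-methyl-5-(propan-2-yl)cyclopent-1-en-1-yl]but-3-en-1-olate | CC1=C([C@@H]([O-])CC=C)[C@](O)(C(C)C)CC1.[K+] | intermediate (not isolated)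
10 | potassium (Z)-[(2R,5R)-2-hydroxy-5-methyl-2-(propan-2-yl)-5-(prop-2-en-1-yl)cyclopentylidene]methanolate | CC(C)[C@]1(O)CC[C@](C)(CC=C)/C1=C/[O-].[K+] | intermediate (not isolated)
11 | (1S,2R,5R)-2-hydroxy-5-methyl-2-(propan-2-yl)-5-(prop-2-en-1-yl)cyclopentane-1-carbaldehyde (CHO cis to isopropyl and allyl) | CC(C)[C@]1(O)CC[C@](C)(CC=C)[C@@H]1C=O | intermediate (not isolated)
12 | (1R,2R,5R)-2-hydroxy-5-methyl-2-(propan-2-yl)-5-(prop-2-en-1-yl)cyclopentane-1-carbaldehyde (CHO cis to OH and CH3) | CC(C)[C@]1(O)CC[C@](C)(CC=C)[C@H]1C=O | intermediate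
13 | (2-methylprop-2-en-1-yl)magnesium chloride | CC(=C)C[Mg]Cl | starting material
14 | (1S)-1-[(1S,2R,5R)-2-hydroxy-5-methyl-2-(propan-2-yl)-5-(prop-2-en-1-yl)cyclopentyl]-3-methylbut-3-en-1-ol | CC(C)[C@]1(O)CC[C@](C)(CC=C)[C@H]1[C@@H](O)CC(C)=C | intermediate
15 | (3R,3aS,4S,8aR)-6,8a-dimethyl-3-(propan-2-yl)-1,2,3,3a,4,5,8,8a-octahydroazulene-3,4-diol | CC(C)[C@]1(O)CC[C@]2(C)CC=C(C)C[C@H](O)[C@H]21 | intermediate
16 | (3R,3aR,8aR)-3-hydroxy-6,8a-dimethyl-3-(propan-2-yl)-2,3,3a,5,8,8a-hexahydroazulen-4(1H)-one | CC(C)[C@]1(O)CC[C@]2(C)CC=C(C)CC(=O)[C@H]21 | intermediate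
17 | (3R,3aS,4R,8aR)-6,8a-dimethyl-3-(propan-2-yl)-1,2,3,3a,4,5,8,8a-octahydroazulene-3,4-diol | CC(C)[C@]1(O)CC[C@]2(C)CC=C(C)C[C@@H](O)[C@H]21 | intermediate
18 | 4-(acetyloxy)benzoyl chloride | CC(=O)Oc1ccc(cc1)C(Cl)=O | starting material
19 | (3R,3aS,4R,8aR)-3-hydroxy-6,8a-dimethyl-3-(propan-2-yl)-1,2,3,3a,4,5,8,8a-octahydroazulen-4-yl 4-(acetyloxy)benzoate | CC(C)[C@]1(O)CC[C@]2(C)CC=C(C)C[C@@H](OC(=O)c3ccc(OC(C)=O)cc3)[C@H]21 | intermediate (not isolated)
20 | (3R,3aS,4R,8aR)-3-hydroxy-6,8a-dimethyl-3-(propan-2-yl)-1,2,3,3a,4,5,8,8a-octahydroazulen-4-yl 4-hydroxybenzoate | CC(C)[C@]1(O)CC[C@]2(C)CC=C(C)C[C@@H](OC(=O)c3ccc(O)cc3)[C@H]21 | intermediate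
21 | (1R,4R,5S,6R,8R,9S)-8,9-epoxy-4-hydroxydaucan-6-yl 4-hydroxybenzoate; epoxide oxygen on the face of H5, opposite the C1 methyl and the ester | CC(C)[C@]1(O)CC[C@]2(C)C[C@@H]3O[C@]3(C)C[C@@H](OC(=O)c3ccc(O)cc3)[C@H]21 | target

**Step count and weak points**

Total: 11 steps. Longest linear sequence: 11 steps (the route is fully linear from 1; 5, 13 and 18 are bought).

The three steps most likely to fail:

Step 4 (the relay reduction). If the reduction does not deliver the 1S carbinol cleanly, the approach changes from controlling the hydride to inverting the Grignard adduct. This fallback sets out from 6, in which the 1R epimer is expected to predominate, and bypasses 7. Mitsunobu reaction (4-nitrobenzoic acid, PPh3, diisopropyl azodicarboxylate, toluene, 0 °C) on the 1R alcohol gives (1S)-1-[(5R)-5-hydroxy-2-methyl-5-(propan-2-yl)cyclopent-1-en-1-yl]but-3-en-1-yl 4-nitrobenzoate F1 with inversion. Methanolysis (K2CO3, MeOH, 0 °C) releases the 1S alcohol, and the route is rejoined at 8.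

Step 5 (the oxy-Cope rearrangement). The risks are loss of facial control if the hydrogen bond does not hold the conformation, a sluggish shift onto the tetrasubstituted alkene, and β-elimination from the enolate. The fallback sets out from 8 and replaces the hydrogen bond by a covalent tether and the anionic by a thermal shift. tBu2Si(OTf)2 and 2,6-lutidine in CH2Cl2 convert the 1,3-diol into the O,O'-di-tert-butylsilylene derivative of 8 (six-membered 1,3,2-dioxasilinane) F2, which locks the carbinol oxygen on the hydroxyl face and the allyl group on the isopropyl face. Heating in 1,2-dichlorobenzene at about 200 °C gives the rearranged bicyclic silyl enol ether, C1 now carrying CH3 and allyl, the enol oxygen and the tertiary oxygen still bridged by Si(tBu)2, F3, with no free enolate present. HF·pyridine in THF followed by the same DBU equilibration returns the route at 12.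

Step 11 (face of epoxidation). If the peracid prefers the wrong face, the approach changes from direct oxygen transfer to a halohydrin, which puts the epoxide on the face opposite to the one the electrophile attacks. The fallback sets out from 19, isolated by leaving out the pyrrolidine treatment in step 10, so that the phenol stays protected against ring bromination. NBS in THF/H2O at 0 °C gives (3R,3aS,4R,6R,7R,8aR)-7-bromo-3,6-dihydroxy-6,8a-dimethyl-3-(propan-2-yl)decahydroazulen-4-yl 4-(acetyloxy)benzoate F4 (bromonium on the face the peracid used, water opening at the tertiary carbon from the other face). K2CO3 in MeOH then closes the epoxide with inversion at the CHBr carbon and removes the aryl acetate in the same operation, arriving at 21.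

**Further compounds**

F1 | step 4 | (1S)-1-[(5R)-5-hydroxy-2-methyl-5-(propan-2-yl)cyclopent-1-en-1-yl]but-3-en-1-yl 4-nitrobenzoate | CC1=C([C@@H](OC(=O)c2ccc(cc2)[N+](=O)[O-])CC=C)[C@](O)(C(C)C)CC1
F2 | step 5 | O,O'-di-tert-butylsilylene derivative of 8 (six-membered 1,3,2-dioxasilinane) | CC1=C2[C@H](CC=C)O[Si](C(C)(C)C)(C(C)(C)C)O[C@@]2(C(C)C)CC1
F3 | step 5 | rearranged bicyclic silyl enol ether, C1 carrying CH3 and allyl, enol oxygen and tertiary oxygen bridged by Si(tBu)2 | C=CC[C@@]1(C)CC[C@]2(C(C)C)O[Si](C(C)(C)C)(C(C)(C)C)OC=C12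
F4 | step 11 | (3R,3aS,4R,6R,7R,8aR)-7-bromo-3,6-dihydroxy-6,8a-dimethyl-3-(propan-2-yl)decahydroazulen-4-yl 4-(acetyloxy)benzoate | CC(C)[C@]1(O)CC[C@]2(C)C[C@@H](Br)[C@](C)(O)C[C@@H](OC(=O)c3ccc(OC(C)=O)cc3)[C@H]21
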